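A single pair of readings misleads. At 60.0 s Tuesday's flask shows 8% target, and at 1.00 min Thursday's flask, with twice the second substrate, shows 7%. That looks like a rate falling with more second substrate, but the gap of 1 percentage point stands against a scatter of 2 points.

the same everywhere: starting material 0.050 M; free enzyme 0.05 mol%
- Tuesday's: second substrate 4 equiv; protic impurity 0.025 M; the very flask that is asked about, followed so far
- Thursday's: second substrate 8 equiv; protic impurity 0.025 M; run made earlier
- flask: second substrate 4.00 equiv; protic impurity 0.0250 M

- Tuesday's (time / s: target / %, starting material / %): 15.0: 0, 99; 30.0: 2, 96; 40.0: 6, 91; 60.0: 8, 92; 80.0: 9, 88
- Thursday's (time / min: target / %, starting material / %): 0.333: 3, 96; 1.00: 7, 92; 2.00: 14, 80; 3.00: 19, 78; 4.00: 30, 72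

(scatter of a reading: 2 percentage points)

- apparent order in second substrate when 20% of the starting material are converted (percent change of the rate of making target for one percent more second substrate charged)
- apparent order in free enzyme when 20% of the starting material are converted (percent change of the rate of making target for one percent more free enzyme charged)
- factor on the rate of making target when 20% of the starting material are converted if free enzyme is charged twice over

- what is said of first product includes idle complex
- the analysis behind the earlier runs scatters by 2 percentage points, standard deviation
- candidate steps: starting material + free enzyme <-> first complex; first complex <-> loaded enzyme + first product; second substrate + loaded enzyme <-> second complex; second complex -> free enzyme + target; second substrate + protic impurity -> quenched reagent; free enzyme + first product <-> idle complex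
- no earlier run changes the charge of free enzyme; that part of a forecast is a guess

A whole run says more than one point. The quantity to carry is the turnover frequency, the target made per minute for each free enzyme charged: the slope of target against time, drawn through the origin over all readings of a run, divided by the loading. Tuesday's flask gives 141 min⁻¹, and Thursday's flask gives 141 min⁻¹. Their ratio of 1.00, for twice the charge, puts my reading of the order in second substrate near zero, though loosely, since Tuesday's readings reach only 9% target.

At that turnover, Tuesday's flask is reckoned to reach 20% conversion at about 2.84 min, inside the span of Thursday's readings up to 4.00 min, so the slope is taken as the rate there. Turnover is counted per enzyme, and the enzyme charge is far below the first product present at that conversion: 2.50 × 10⁻⁵ M against 0.0100 M. My guess, untested by any run, is therefore order one in free enzyme and a factor of two on doubling.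

The forecast gives 0.15 for second substrate, above my near-zero reading, with 1 for free enzyme and 2 for doubling, holding that “Doubling the second substrate therefore hardly changes the rate”.

The flask gives 0.065 for second substrate, 1.0 for free enzyme and a factor of 2.01 on doubling.

    starting material + free enzyme ⇌ first complex (K = 17.0 M⁻¹, k = 980 M⁻¹ s⁻¹)
    first complex ⇌ loaded enzyme + first product (K = 0.570 M, k = 370 s⁻¹)
    second substrate + loaded enzyme ⇌ second complex (K = 97.0 M⁻¹, k = 2300 M⁻¹ s⁻¹)
    second complex → free enzyme + target (k = 2.70 s⁻¹)
    second substrate + protic impurity → quenched reagent (k = 0.0310 M⁻¹ s⁻¹)
    free enzyme + first product ⇌ idle complex (K = 11.0 M⁻¹, k = 0.110 M⁻¹ s⁻¹)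

Second complex, the resting state of the round, holds 87.0% of the catalyst at 2.00 min. The turnover frequency of 141 min⁻¹ on a loading of 0.05 mol% makes 28.2% target in 4.00 min, and the flask holds 28.2% target at 4.00 min.

The readings are simulated from invented constants.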